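**Assumption (one line):** locants C1–C15 are the germacranolide positions of the target (C1 ketone, C4/C5 epoxide, C6 lactone O, C7/C11/C12/C13 lactone carbons with C13 = CH2OAc, C8 ester, C10 acetate); the SMILES is read as (4R,5R,6S,8S,10R) with a trans epoxide.

## Retrosynthetic overview

1. Last step: the 7(11)-butenolide with its 13-OAc is unveiled by syn-dehydration of an 11-hydroxy-13-acetoxy lactone, which is the masked form of an α-methylene lactone; the C8 methacrylate and C1 ketone come from late functional-group changes.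
2. Ten-membered ring (formed third): C1–C2 closure by intramolecular Nozaki–Hiyama–Kishi reaction of an (E)-vinyl iodide with the C1 aldehyde, then oxidation and conjugate reduction.
3. Key fragment union at C7–C8: intermolecular zinc Barbier allylation of a (R)-β-acetoxy aldehyde (C8–C10 and C1, from L-lactic acid by Seebach alkylation) with a 3-(bromomethyl)butenolide (C3–C7, C11–C13).
4. Ring order: epoxide first (directed epoxidation of a kinetically resolved dienol), butenolide second (ring-closing metathesis), carbocycle third.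

## Route

**Step 1**
Reactants: 1 (S)-lactic acid; 2 pivalaldehyde
Product: 3 (2S,5S)-2-tert-butyl-5-methyl-1,3-dioxolan-4-one
Conditions: p-TsOH (cat.), H2SO4 (cat.), pentane, reflux (Dean–Stark); recrystallisation at −78 °C
Reagents that add atoms: none
Why: Acid-catalysed acetalisation (Seebach dioxolanone) gives mainly the cis acetal, which is purified by crystallisation and stores the lactate chirality in the acetal centre.

**Step 2**
Reactants: 3 (2S,5S)-2-tert-butyl-5-methyl-1,3-dioxolan-4-one; 4 allyl bromide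
Product: 6 (2S,5R)-2-tert-butyl-5-methyl-5-(prop-2-en-1-yl)-1,3-dioxolan-4-one, via lithium enolate 5 (not isolated)
Conditions: LiN(iPr)2, THF, −78 °C; then allyl bromide, −78 → −20 °C
Reagents that add atoms: none
Why: Seebach self-regeneration of stereocentres: the enolate is alkylated anti to the tert-butyl group, so allyl replaces H with retention and sets the quaternary C10 centre.

**Step 3**
Reactants: 6 (2S,5R)-2-tert-butyl-5-methyl-5-(prop-2-en-1-yl)-1,3-dioxolan-4-one
Product: 7 (2R)-2-methylpent-4-ene-1,2-diol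
Conditions: LiAlH4, Et2O, 0 °C → rt
Reagents that add atoms: none
Why: Hydride reduction of the acylal carbonyl releases the diol and leaves the quaternary stereocentre untouched.

**Step 4**
Reactants: 7 (2R)-2-methylpent-4-ene-1,2-diol
Product: 8 (2R)-1-[(4-methoxybenzyl)oxy]-2-methylpent-4-en-2-ol
Conditions: NaH (1.05 equiv), 4-methoxybenzyl chloride, Bu4NI (cat.), THF/DMF, 0 °C → rt
Reagents that add atoms: 4-methoxybenzyl chloride, COc1ccc(CCl)cc1
Why: Williamson etherification occurs at the unhindered primary alkoxide and not at the tertiary hydroxyl.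

**Step 5**
Reactants: 8 (2R)-1-[(4-methoxybenzyl)oxy]-2-methylpent-4-en-2-ol
Product: 9 (2R)-1-[(4-methoxybenzyl)oxy]-2-methylpent-4-en-2-yl acetate
Conditions: Ac2O, Et3N, DMAP (0.2 equiv), CH2Cl2, rt, 24 h
Reagents that add atoms: acetic anhydride, CC(=O)OC(C)=O
Why: DMAP-catalysed acylation installs the tertiary C10 acetate early on a simple substrate, where forcing conditions are harmless.

**Step 6**
Reactants: 9 (2R)-1-[(4-methoxybenzyl)oxy]-2-methylpent-4-en-2-yl acetate
Product: 11 (2R)-1-[(4-methoxybenzyl)oxy]-2-methyl-4-oxobutan-2-yl acetate, via ozonide 10 (not isolated)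
Conditions: O3, CH2Cl2, −78 °C; then PPh3, −78 °C → rt
Reagents that add atoms: ozone, [O-][O+]=O
Why: Ozonolysis with neutral reductive work-up gives the C8 aldehyde without base, so the β-acetoxy aldehyde does not eliminate.

**Step 7**
Reactants: 12 propargyl alcohol
Product: 14 (2E)-3-iodo-2-methylprop-2-en-1-ol, via alkenylalane 13 (not isolated)
Conditions: AlMe3, Cp2ZrCl2 (0.25 equiv), CH2Cl2, 0 °C → rt; then I2, THF, −30 → 0 °C
Reagents that add atoms: trimethylaluminium, C[Al](C)C; iodine, [I][I]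
Why: Negishi zirconium-catalysed carboalumination adds Me and Al syn across the alkyne, and iodinolysis with retention gives the E-iodide that fixes the C4=C5 geometry.

**Step 8**
Reactants: 14 (2E)-3-iodo-2-methylprop-2-en-1-ol
Product: 15 tert-butyl{[(2E)-3-iodo-2-methylprop-2-en-1-yl]oxy}dimethylsilane
Conditions: TBSCl, imidazole, DMF, rt
Reagents that add atoms: tert-butyldimethylsilyl chloride, CC(C)(C)[Si](C)(C)Cl
Why: Standard silylation protects the future C3 hydroxyl.

**Step 9**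
Reactants: 15 tert-butyl{[(2E)-3-iodo-2-methylprop-2-en-1-yl]oxy}dimethylsilane; 16 acrolein
Product: 18 rac-(4E)-6-[(tert-butyldimethylsilyl)oxy]-5-methylhexa-1,4-dien-3-ol, via alkenyllithium 17 (not isolated)
Conditions: t-BuLi (2.1 equiv), Et2O, −78 °C; then acrolein, −78 °C
Reagents that add atoms: none
Why: Iodine–lithium exchange proceeds with retention of alkene geometry and the alkenyllithium adds 1,2 to acrolein to give the racemic divinyl carbinol (C6).

**Step 10**
Reactants: 18 rac-(4E)-6-[(tert-butyldimethylsilyl)oxy]-5-methylhexa-1,4-dien-3-ol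
Product: 19 (3S,4E)-6-[(tert-butyldimethylsilyl)oxy]-5-methylhexa-1,4-dien-3-ol
Conditions: Ti(OiPr)4, D-(−)-diisopropyl tartrate, t-BuOOH (0.6 equiv), 4 Å MS, CH2Cl2, −20 °C, to ca. 55–60% conversion
Reagents that add atoms: none
Why: Sharpless kinetic resolution: with D-(−)-tartrate the (3R)-enantiomer is epoxidised quickly at its trisubstituted alkene (erythro product), so the (3S)-alcohol with the C6 configuration of the target is recovered in high ee.

**Step 11**
Reactants: 19 (3S,4E)-6-[(tert-butyldimethylsilyl)oxy]-5-methylhexa-1,4-dien-3-ol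
Product: 20 (1S)-1-[(2R,3R)-3-{[(tert-butyldimethylsilyl)oxy]methyl}-3-methyloxiran-2-yl]prop-2-en-1-ol
Conditions: mCPBA, CH2Cl2, 0 °C
Reagents that add atoms: 3-chloroperoxybenzoic acid, OOC(=O)c1cccc(Cl)c1
Why: Hydroxyl-directed (Henbest) epoxidation of the electron-rich trisubstituted alkene is controlled by A(1,3) strain from the cis methyl group and gives the threo epoxy alcohol, setting C4 and C5 (4R,5R) from C6.

**Step 12**
Reactants: 21 2-(bromomethyl)acrylic acid; 22 4-methoxybenzyl alcohol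
Product: 23 2-{[(4-methoxybenzyl)oxy]methyl}acrylic acid
Conditions: NaH (2.2 equiv), THF, 0 °C → rt; aq HCl work-up
Reagents that add atoms: none
Why: The alkoxide displaces the activated allylic bromide (SN2/SN2', Williamson type) on the carboxylate salt to give the protected C11–C13 acrylate unit.

**Step 13**
Reactants: 20 (1S)-1-[(2R,3R)-3-{[(tert-butyldimethylsilyl)oxy]methyl}-3-methyloxiran-2-yl]prop-2-en-1-ol; 23 2-{[(4-methoxybenzyl)oxy]methyl}acrylic acid
Product: 24 (1S)-1-[(2R,3R)-3-{[(tert-butyldimethylsilyl)oxy]methyl}-3-methyloxiran-2-yl]prop-2-en-1-yl 2-{[(4-methoxybenzyl)oxy]methyl}acrylate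
Conditions: DCC, DMAP (cat.), CH2Cl2, 0 °C → rt
Reagents that add atoms: none
Why: Steglich esterification acylates the C6 hydroxyl with retention under conditions that leave the epoxide intact.

**Step 14**
Reactants: 24 the diene ester
Product: 25 (5S)-5-[(2R,3R)-3-{[(tert-butyldimethylsilyl)oxy]methyl}-3-methyloxiran-2-yl]-3-{[(4-methoxybenzyl)oxy]methyl}furan-2(5H)-one
Conditions: second-generation Grubbs catalyst RuCl2(=CHPh)(PCy3)(SIMes) (5 mol%), CH2Cl2, 40 °C, 5 mM
Reagents that add atoms: none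
Why: Ring-closing metathesis of the vinyl group with the 1,1-disubstituted acrylate closes the five-membered butenolide (C7=C11) with loss of ethene, without any base near the acidic C6–H.

**Step 15**
Reactants: 25 the PMB-protected butenolide
Product: 26 (5S)-5-[(2R,3R)-3-{[(tert-butyldimethylsilyl)oxy]methyl}-3-methyloxiran-2-yl]-3-(hydroxymethyl)furan-2(5H)-one
Conditions: DDQ, CH2Cl2/pH 7 buffer, 0 °C → rt
Reagents that add atoms: none
Why: Oxidative cleavage of the 4-methoxybenzyl ether is neutral and leaves the silyl ether, epoxide and butenolide untouched.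

**Step 16**
Reactants: 26 the hydroxymethyl butenolide
Product: 27 (5S)-3-(bromomethyl)-5-[(2R,3R)-3-{[(tert-butyldimethylsilyl)oxy]methyl}-3-methyloxiran-2-yl]furan-2(5H)-one
Conditions: CBr4, PPh3, CH2Cl2, 0 °C
Reagents that add atoms: carbon tetrabromide, BrC(Br)(Br)Br
Why: Appel bromination of the primary allylic alcohol is fast and neutral and gives the allyl bromide for the fragment coupling.

**Step 17 (key fragment union, C7–C8)**
Reactants: 27 the bromomethyl butenolide; 11 (2R)-1-[(4-methoxybenzyl)oxy]-2-methyl-4-oxobutan-2-yl acetate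
Product: 29 coupled α-methylene-γ-butyrolactone alcohol (H-6/H-7 trans; 8S-OH; 10R-OAc; C1-OPMB; C3-OTBS; 4,5-epoxide), via allylzinc bromide 28 (not isolated)
Conditions: Zn dust, THF/sat. aq NH4Cl, 0 °C → rt
Reagents that add atoms: none
Why: Zinc Barbier carbonyl allylation: the cyclic allylzinc attacks through its γ-carbon (C7) anti to the C6 substituent in a chair Zimmerman–Traxler transition state with the aldehyde chain equatorial, giving the 6,7-trans lactone and the 8S carbinol.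

**Step 18**
Reactants: 29 the coupled alcohol
Product: 30 8-O-TBS ether of 29
Conditions: TBSOTf, 2,6-lutidine, CH2Cl2, −78 → −20 °C
Reagents that add atoms: tert-butyldimethylsilyl triflate, CC(C)(C)[Si](C)(C)OS(=O)(=O)C(F)(F)F
Why: Fast low-temperature silylation blocks the C8 hydroxyl before the neighbouring tertiary acetate can migrate.

**Step 19**
Reactants: 30 the silyl ether
Product: 31 11,13-diol (saturated lactone; 11-OH cis to H-7)
Conditions: OsO4 (5 mol%), NMO, acetone/H2O, rt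
Reagents that add atoms: N-methylmorpholine N-oxide, C[N+]1([O-])CCOCC1; water, O
Why: Upjohn dihydroxylation of the only alkene occurs anti to the bulky C7 side chain and masks the α-methylene lactone for the later Cr, Ni and Cu steps.

**Step 20**
Reactants: 31 the diol
Product: 32 13-acetate (11-OH free)
Conditions: Ac2O, pyridine, DMAP (cat.), CH2Cl2, 0 °C
Reagents that add atoms: acetic anhydride, CC(=O)OC(C)=O
Why: Acylation is selective for the primary C13 hydroxyl over the hindered tertiary α-hydroxy lactone and installs the target's 13-OAc.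

**Step 21**
Reactants: 32 the 13-acetate
Product: 33 C3 primary alcohol (8-OTBS retained)
Conditions: HF·pyridine, pyridine, THF, 0 °C
Reagents that add atoms: none
Why: Buffered HF·pyridine cleaves the primary silyl ether much faster than the hindered secondary one and tolerates the epoxide.

**Step 22**
Reactants: 33 the C3 alcohol
Product: 34 C3 aldehyde (α,β-epoxy aldehyde)
Conditions: Dess–Martin periodinane, pyridine, CH2Cl2, 0 °C → rt
Reagents that add atoms: none
Why: Buffered Dess–Martin oxidation gives the non-enolisable epoxy aldehyde and leaves the tertiary alcohol alone.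

**Step 23**
Reactants: 34 the C3 aldehyde
Product: 35 (E)-vinyl iodide (C2=C3)
Conditions: CrCl2, CHI3, THF, 0 °C → rt
Reagents that add atoms: iodoform, IC(I)I
Why: Takai olefination is non-basic, adds C2, and gives the E-iodoalkene from the hindered aldehyde.

**Step 24**
Reactants: 35 the vinyl iodide
Product: 36 C1 primary alcohol
Conditions: DDQ, CH2Cl2/pH 7 buffer, 0 °C
Reagents that add atoms: none
Why: Oxidative removal of the 4-methoxybenzyl group is neutral, which suppresses 1,2-acetyl migration from O10, and spares the vinyl iodide and epoxide.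

**Step 25**
Reactants: 36 the C1 alcohol
Product: 37 C1 aldehyde
Conditions: Dess–Martin periodinane, pyridine, CH2Cl2, rt
Reagents that add atoms: none
Why: Dess–Martin oxidation, run at once on crude 36, gives the non-enolisable α-acetoxy aldehyde.

**Step 26**
Reactants: 37 the iodo aldehyde
Product: 39 macrocyclic (E)-allylic alcohol (C1 epimers), via alkenylchromium dichloride 38 (not isolated)
Conditions: CrCl2 (10 equiv), NiCl2 (1 mol%), DMSO, rt, 1 mM (slow addition)
Reagents that add atoms: none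
Why: Nozaki–Hiyama–Kishi macrocyclisation (zerovalent nickel inserts into C–I, then transmetalation to trivalent chromium) adds the alkenyl group chemoselectively to the aldehyde; the new C1 centre is irrelevant and the E-alkene keeps the C1–OH away from the epoxide.

**Step 27**
Reactants: 39 the allylic alcohol
Product: 40 macrocyclic (E)-enone (C1 ketone)
Conditions: Dess–Martin periodinane, pyridine, CH2Cl2, 0 °C
Reagents that add atoms: none
Why: Buffered Dess–Martin oxidation removes the C1 stereocentre and gives the ketone without acid.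

**Step 28**
Reactants: 40 the enone
Product: 42 saturated macrocyclic ketone, via copper enolate 41 (not isolated)
Conditions: [(Ph3P)CuH]6, PhH, H2O (trace), rt
Reagents that add atoms: none
Why: Stryker conjugate reduction delivers hydride to C3 of the enone only, and leaves the saturated lactone, epoxide and acetates untouched.

**Step 29**
Reactants: 42 the ketone
Product: 43 C8 alcohol
Conditions: Bu4NF, AcOH, THF, 0 °C → rt
Reagents that add atoms: none
Why: Acetic-acid-buffered fluoride removes the remaining silyl ether without the acid that would trigger keto-epoxide cyclisation.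

**Step 30**
Reactants: 43 the C8 alcohol
Product: 44 8-O-methacrylate (11-OH, 13-OAc)
Conditions: methacrylic anhydride, Et3N, DMAP (cat.), CH2Cl2, 0 °C
Reagents that add atoms: methacrylic anhydride, C=C(C)C(=O)OC(=O)C(C)=C
Why: DMAP-catalysed acylation takes the secondary C8 hydroxyl with retention while the tertiary C11 hydroxyl does not react.

**Step 31**
Reactants: 44 the 11-hydroxy lactone
Product: 46 glaucolide A, via C11 sulfamate ester 45 (not isolated)
Conditions: Burgess reagent (Et3N+SO2N−CO2Me), PhH, 50 °C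
Reagents that add atoms: none
Why: Burgess dehydration (syn-Ei) removes the C11 sulfamate with the cis H-7, away from the oxygen-bearing C13, and gives the tetrasubstituted 7(11)-butenolide under neutral conditions as the last step because the product is sensitive to base and acid.

## Compound list

1 | (S)-lactic acid | C[C@H](O)C(=O)O | starting material
2 | pivalaldehyde | CC(C)(C)C=O | starting material
3 | (2S,5S)-2-tert-butyl-5-methyl-1,3-dioxolan-4-one | C[C@@H]1O[C@H](C(C)(C)C)OC1=O | intermediate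
4 | allyl bromide | C=CCBr | starting material
5 | lithium enolate of 3, lithium (2S)-2-tert-butyl-5-methyl-1,3-dioxol-4-olate | CC1=C(O[Li])O[C@@H](C(C)(C)C)O1 | intermediate
6 | (2S,5R)-2-tert-butyl-5-methyl-5-(prop-2-en-1-yl)-1,3-dioxolan-4-one | C=CC[C@@]1(C)O[C@H](C(C)(C)C)OC1=O | intermediate
7 | (2R)-2-methylpent-4-ene-1,2-diol | C=CC[C@@](C)(O)CO | intermediate
8 | (2R)-1-[(4-methoxybenzyl)oxy]-2-methylpent-4-en-2-ol | C=CC[C@@](C)(O)COCc1ccc(OC)cc1 | intermediate
9 | (2R)-1-[(4-methoxybenzyl)oxy]-2-methylpent-4-en-2-yl acetate | C=CC[C@@](C)(OC(C)=O)COCc1ccc(OC)cc1 | intermediate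
10 | ozonide of 9 (3-substituted 1,2,4-trioxolane) | COc1ccc(COC[C@](C)(OC(C)=O)CC2OCOO2)cc1 | intermediate
11 | (2R)-1-[(4-methoxybenzyl)oxy]-2-methyl-4-oxobutan-2-yl acetate (C8 aldehyde fragment) | COc1ccc(COC[C@](C)(OC(C)=O)CC=O)cc1 | intermediate
12 | propargyl alcohol | C#CCO | starting material
13 | (E)-alkenylalane, dimethylaluminium alkoxide of (E)-3-(dimethylalumanyl)-2-methylprop-2-en-1-ol | C[Al](C)OC/C(C)=C/[Al](C)C | intermediate
14 | (2E)-3-iodo-2-methylprop-2-en-1-ol | OC/C(C)=C/I | intermediate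
15 | tert-butyl{[(2E)-3-iodo-2-methylprop-2-en-1-yl]oxy}dimethylsilane | CC(C)(C)[Si](C)(C)OC/C(C)=C/I | intermediate
16 | acrolein | C=CC=O | starting material
17 | (E)-3-[(tert-butyldimethylsilyl)oxy]-2-methylprop-1-enyllithium | CC(C)(C)[Si](C)(C)OC/C(C)=C/[Li] | intermediate
18 | rac-(4E)-6-[(tert-butyldimethylsilyl)oxy]-5-methylhexa-1,4-dien-3-ol | C=CC(O)/C=C(\C)CO[Si](C)(C)C(C)(C)C | intermediate
19 | (3S,4E)-6-[(tert-butyldimethylsilyl)oxy]-5-methylhexa-1,4-dien-3-ol | C=C[C@H](O)/C=C(\C)CO[Si](C)(C)C(C)(C)C | intermediate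
20 | (1S)-1-[(2R,3R)-3-{[(tert-butyldimethylsilyl)oxy]methyl}-3-methyloxiran-2-yl]prop-2-en-1-ol | C=C[C@H](O)[C@H]1O[C@]1(C)CO[Si](C)(C)C(C)(C)C | intermediate
21 | 2-(bromomethyl)acrylic acid | C=C(CBr)C(=O)O | starting material
22 | 4-methoxybenzyl alcohol | COc1ccc(CO)cc1 | starting material
23 | 2-{[(4-methoxybenzyl)oxy]methyl}acrylic acid | C=C(COCc1ccc(OC)cc1)C(=O)O | intermediate
24 | (1S)-1-[(2R,3R)-3-{[(tert-butyldimethylsilyl)oxy]methyl}-3-methyloxiran-2-yl]prop-2-en-1-yl 2-{[(4-methoxybenzyl)oxy]methyl}acrylate | C=C[C@H](OC(=O)C(=C)COCc1ccc(OC)cc1)[C@H]2O[C@]2(C)CO[Si](C)(C)C(C)(C)C | intermediate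
25 | (5S)-5-[(2R,3R)-3-{[(tert-butyldimethylsilyl)oxy]methyl}-3-methyloxiran-2-yl]-3-{[(4-methoxybenzyl)oxy]methyl}furan-2(5H)-one | COc1ccc(COCC2=C[C@H](OC2=O)[C@H]3O[C@]3(C)CO[Si](C)(C)C(C)(C)C)cc1 | intermediate
26 | (5S)-5-[(2R,3R)-3-{[(tert-butyldimethylsilyl)oxy]methyl}-3-methyloxiran-2-yl]-3-(hydroxymethyl)furan-2(5H)-one | OCC1=C[C@H](OC1=O)[C@H]2O[C@]2(C)CO[Si](C)(C)C(C)(C)C | intermediate
27 | (5S)-3-(bromomethyl)-5-[(2R,3R)-3-{[(tert-butyldimethylsilyl)oxy]methyl}-3-methyloxiran-2-yl]furan-2(5H)-one | BrCC1=C[C@H](OC1=O)[C@H]2O[C@]2(C)CO[Si](C)(C)C(C)(C)C | intermediate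
28 | allylzinc bromide from 27 | Br[Zn]CC1=C[C@H](OC1=O)[C@H]2O[C@]2(C)CO[Si](C)(C)C(C)(C)C | intermediate
29 | coupled alcohol: 11(13)-methylene 12,6-lactone, H-6/H-7 trans, 8S-OH, 10R-OAc, C1-OPMB, C3-OTBS, (4R,5R)-epoxide | COc1ccc(COC[C@](C)(OC(C)=O)C[C@H](O)[C@H]2C(=C)C(=O)O[C@@H]2[C@H]3O[C@]3(C)CO[Si](C)(C)C(C)(C)C)cc1 | intermediate
30 | 8-O-TBS ether of 29 | COc1ccc(COC[C@](C)(OC(C)=O)C[C@H](O[Si](C)(C)C(C)(C)C)[C@H]2C(=C)C(=O)O[C@@H]2[C@H]3O[C@]3(C)CO[Si](C)(C)C(C)(C)C)cc1 | intermediate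
31 | 11,13-diol of 30 (11-OH cis to H-7) | COc1ccc(COC[C@](C)(OC(C)=O)C[C@H](O[Si](C)(C)C(C)(C)C)[C@H]2[C@@](O)(CO)C(=O)O[C@@H]2[C@H]3O[C@]3(C)CO[Si](C)(C)C(C)(C)C)cc1 | intermediate
32 | 13-acetate of 31 | COc1ccc(COC[C@](C)(OC(C)=O)C[C@H](O[Si](C)(C)C(C)(C)C)[C@H]2[C@@](O)(COC(C)=O)C(=O)O[C@@H]2[C@H]3O[C@]3(C)CO[Si](C)(C)C(C)(C)C)cc1 | intermediate
33 | C3 primary alcohol (3-O-desilyl 32) | COc1ccc(COC[C@](C)(OC(C)=O)C[C@H](O[Si](C)(C)C(C)(C)C)[C@H]2[C@@](O)(COC(C)=O)C(=O)O[C@@H]2[C@H]3O[C@]3(C)CO)cc1 | intermediate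
34 | C3 aldehyde (epoxy aldehyde) | COc1ccc(COC[C@](C)(OC(C)=O)C[C@H](O[Si](C)(C)C(C)(C)C)[C@H]2[C@@](O)(COC(C)=O)C(=O)O[C@@H]2[C@H]3O[C@]3(C)C=O)cc1 | intermediate
35 | (E)-vinyl iodide (C2=C3), C1-OPMB | COc1ccc(COC[C@](C)(OC(C)=O)C[C@H](O[Si](C)(C)C(C)(C)C)[C@H]2[C@@](O)(COC(C)=O)C(=O)O[C@@H]2[C@H]3O[C@]3(C)/C=C/I)cc1 | intermediate
36 | C1 primary alcohol of 35 | OC[C@](C)(OC(C)=O)C[C@H](O[Si](C)(C)C(C)(C)C)[C@H]1[C@@](O)(COC(C)=O)C(=O)O[C@@H]1[C@H]2O[C@]2(C)/C=C/I | intermediate
37 | C1 aldehyde (seco iodo aldehyde) | O=C[C@](C)(OC(C)=O)C[C@H](O[Si](C)(C)C(C)(C)C)[C@H]1[C@@](O)(COC(C)=O)C(=O)O[C@@H]1[C@H]2O[C@]2(C)/C=C/I | intermediate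
38 | alkenylchromium dichloride from 37 | O=C[C@](C)(OC(C)=O)C[C@H](O[Si](C)(C)C(C)(C)C)[C@H]1[C@@](O)(COC(C)=O)C(=O)O[C@@H]1[C@H]2O[C@]2(C)/C=C/[Cr](Cl)Cl | intermediate
39 | ten-membered (2E)-allylic alcohol (1-OH epimers), 8-OTBS, 10-OAc, 11-OH, 13-OAc, 4,5-epoxide | CC(C)(C)[Si](C)(C)O[C@H]1C[C@@](C)(OC(C)=O)C(O)/C=C/[C@@]2(C)O[C@@H]2[C@H]2OC(=O)[C@](O)(COC(C)=O)[C@H]12 | intermediate
40 | ten-membered (2E)-en-1-one | CC(C)(C)[Si](C)(C)O[C@H]1C[C@@](C)(OC(C)=O)C(=O)/C=C/[C@@]2(C)O[C@@H]2[C@H]2OC(=O)[C@](O)(COC(C)=O)[C@H]12 | intermediate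
41 | copper enolate of 42 (monovalent copper, Ph3P ligand not drawn) | CC(C)(C)[Si](C)(C)O[C@H]1C[C@@](C)(OC(C)=O)C(O[Cu])=CC[C@@]2(C)O[C@@H]2[C@H]2OC(=O)[C@](O)(COC(C)=O)[C@H]12 | intermediate
42 | saturated 1-ketone, 8-OTBS, 11-OH, 13-OAc | CC(C)(C)[Si](C)(C)O[C@H]1C[C@@](C)(OC(C)=O)C(=O)CC[C@@]2(C)O[C@@H]2[C@H]2OC(=O)[C@](O)(COC(C)=O)[C@H]12 | intermediate
43 | 8-alcohol (8-O-desilyl 42) | O[C@H]1C[C@@](C)(OC(C)=O)C(=O)CC[C@@]2(C)O[C@@H]2[C@H]2OC(=O)[C@](O)(COC(C)=O)[C@H]12 | intermediate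
44 | 8-O-methacrylate, 11-hydroxy-11,13-dihydro precursor of the target | C=C(C)C(=O)O[C@H]1C[C@@](C)(OC(C)=O)C(=O)CC[C@@]2(C)O[C@@H]2[C@H]2OC(=O)[C@](O)(COC(C)=O)[C@H]12 | intermediate
45 | C11 O-[N-(methoxycarbonyl)sulfamate] of 44, triethylammonium salt | C=C(C)C(=O)O[C@H]1C[C@@](C)(OC(C)=O)C(=O)CC[C@@]2(C)O[C@@H]2[C@H]2OC(=O)[C@](OS(=O)(=O)[N-]C(=O)OC)(COC(C)=O)[C@H]12.CC[NH+](CC)CC | intermediate
46 | glaucolide A | C=C(C)C(=O)O[C@H]1C[C@@](C)(OC(C)=O)C(=O)CC[C@@]2(C)O[C@@H]2[C@H]2OC(=O)C(COC(C)=O)=C12 | target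

## Summary

Total step count: 31. Longest linear sequence: 24 steps (12 → 46 through steps 7–11 and 13–31).

Three steps most likely to fail:

**Step 26 (ten-membered ring closure by Cr/Ni).** Strain and oligomerisation may defeat the cyclisation. The fallback closes the ring by olefin metathesis at C2=C3 instead. It sets out from 34: Wittig methylenation (Ph3PCH3Br, KN(SiMe3)2, THF, −78 → 0 °C) gives the vinyl epoxide F1; DDQ gives the C1 alcohol F2; Dess–Martin oxidation gives the aldehyde F3; chemoselective vinylation (CH2=CHBr, CrCl2, NiCl2 cat., DMF) gives the divinyl carbinol F4; ring-closing metathesis (second-generation Hoveyda–Grubbs catalyst RuCl2(=CH-2-iPrOC6H4)(SIMes), PhMe, 80 °C, 1 mM) gives the cyclodecenol F5 (mainly Z expected); Dess–Martin oxidation gives the enone F6; conjugate reduction with [(Ph3P)CuH]6 as in step 28 comes back to the route at 42.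

**Step 23 (Takai olefination of the α,β-epoxy aldehyde).** Divalent chromium may open the epoxide reductively. The fallback uses a phosphorus ylide and the Z series. It sets out from 34: Stork–Zhao Wittig olefination (Ph3P+CH2I I−, NaN(SiMe3)2, THF, −78 °C) gives the (Z)-iodoalkene F7; DDQ gives the alcohol F8; Dess–Martin oxidation gives the aldehyde F9; CrCl2/NiCl2 cyclisation as in step 26 gives the (Z)-cyclodecenol F5, oxidation gives the (Z)-enone F6, and conjugate reduction comes back to the route at 42.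

**Step 17 (Barbier coupling, configuration at C8).** The C–C bond formation is dependable, but the C8 configuration rests on a transition-state argument. The fallback corrects it after the coupling. It sets out from 27 and 11: if the zinc reaction gives mainly the 8-epimeric alcohol F10, Mitsunobu inversion (PPh3, DIAD, HCO2H, PhMe, 0 °C) gives the formate F11 with the required 8S configuration, and mild methanolysis (KHCO3, MeOH, 0 °C) comes back to the route at 29.

## Further compounds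

F1 | step 26 | C3-vinyl epoxide (34 with CH=CH2 in place of CHO) | COc1ccc(COC[C@](C)(OC(C)=O)C[C@H](O[Si](C)(C)C(C)(C)C)[C@H]2[C@@](O)(COC(C)=O)C(=O)O[C@@H]2[C@H]3O[C@]3(C)C=C)cc1
F2 | step 26 | C1 primary alcohol of F1 | OC[C@](C)(OC(C)=O)C[C@H](O[Si](C)(C)C(C)(C)C)[C@H]1[C@@](O)(COC(C)=O)C(=O)O[C@@H]1[C@H]2O[C@]2(C)C=C
F3 | step 26 | C1 aldehyde of F1 | O=C[C@](C)(OC(C)=O)C[C@H](O[Si](C)(C)C(C)(C)C)[C@H]1[C@@](O)(COC(C)=O)C(=O)O[C@@H]1[C@H]2O[C@]2(C)C=C
F4 | step 26 | divinyl carbinol (C1 epimers) for metathesis | C=CC(O)[C@](C)(OC(C)=O)C[C@H](O[Si](C)(C)C(C)(C)C)[C@H]1[C@@](O)(COC(C)=O)C(=O)O[C@@H]1[C@H]2O[C@]2(C)C=C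
F5 | step 26 | ten-membered (2Z)-allylic alcohol (C1 epimers) | CC(C)(C)[Si](C)(C)O[C@H]1C[C@@](C)(OC(C)=O)C(O)/C=C\[C@@]2(C)O[C@@H]2[C@H]2OC(=O)[C@](O)(COC(C)=O)[C@H]12
F6 | step 26 | ten-membered (2Z)-en-1-one | CC(C)(C)[Si](C)(C)O[C@H]1C[C@@](C)(OC(C)=O)C(=O)/C=C\[C@@]2(C)O[C@@H]2[C@H]2OC(=O)[C@](O)(COC(C)=O)[C@H]12
F7 | step 23 | (Z)-vinyl iodide, C1-OPMB | COc1ccc(COC[C@](C)(OC(C)=O)C[C@H](O[Si](C)(C)C(C)(C)C)[C@H]2[C@@](O)(COC(C)=O)C(=O)O[C@@H]2[C@H]3O[C@]3(C)/C=C\I)cc1
F8 | step 23 | C1 alcohol of the (Z)-vinyl iodide | OC[C@](C)(OC(C)=O)C[C@H](O[Si](C)(C)C(C)(C)C)[C@H]1[C@@](O)(COC(C)=O)C(=O)O[C@@H]1[C@H]2O[C@]2(C)/C=C\I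
F9 | step 23 | C1 aldehyde of the (Z)-vinyl iodide | O=C[C@](C)(OC(C)=O)C[C@H](O[Si](C)(C)C(C)(C)C)[C@H]1[C@@](O)(COC(C)=O)C(=O)O[C@@H]1[C@H]2O[C@]2(C)/C=C\I
F10 | step 17 | 8-epimer of 29 (8R alcohol) | COc1ccc(COC[C@](C)(OC(C)=O)C[C@@H](O)[C@H]2C(=C)C(=O)O[C@@H]2[C@H]3O[C@]3(C)CO[Si](C)(C)C(C)(C)C)cc1
F11 | step 17 | 8-O-formate of 29 (8S) | COc1ccc(COC[C@](C)(OC(C)=O)C[C@H](OC=O)[C@H]2C(=C)C(=O)O[C@@H]2[C@H]3O[C@]3(C)CO[Si](C)(C)C(C)(C)C)cc1
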